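**Plan**

1. Retrosynthetic cuts (ent-kaurane locants): C16=C17 (α-methylenation); C13–C16 (ring D, palladium cycloalkenylation of a C15 enol silane); C9–C11 and C8–C14 (Diels–Alder, ring C); C8=C9 and O–C7 (Knoevenagel–lactonisation, spiro δ-lactone); C3–C4 and C5–C10 (double Michael, ring A); then back to a cyclic malonate, 3-chloropropanoyl chloride and a C5 enal.
2. Forward order: open-chain keto ester → temporary γ-lactone C20(=O)–O–C6 → ring A → lactone reduced away → spiro δ-lactone → ring C → ring D → exo-methylene.
3. Enabling feature: C10 lies between the C1 and C20 carbonyls, C4 is α to the C19 aldehyde and C3 is β to the C1 ketone (a 1,5-dicarbonyl across C3–C4). A β-keto ester tethered through its C20 ester to O6 of the enal can therefore add C10 to C5 and then C4 to C3. C20, C6 and C19 all lie on one face of ring A.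
4. Temporary helpers: chloride (masked vinyl ketone), the C20–O–C6 lactone, the allyl group (masked C9 aldehyde) and a TBDPS ether on O19.
5. Stereochemistry: C5 from a chiral primary-amine (iminium) catalyst; C10 by allylation trans to the C5 side chain; C4 in the chair-like ring closure; C1 by axial hydride delivery; C8/C9 by a face-selective suprafacial Diels–Alder reaction; C13 by the bridging geometry.

Key step: step 4

Assumption: the quinine-derived primary amine is taken to give the C5 configuration drawn; if the sense of induction is the opposite, the quinidine-derived pseudo-enantiomer is used.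
Assumption: compound 1, an industrial C5 building block, is taken as commercially available.
Remark: C1–C20 below are the ent-kaurane locants of the target (C7 lactone carbonyl, C15 ketone, C17 methylene, C18 methyl, C19 CH2OH, C20 lactone CH2, C6 CH2OAc).

**Route**

Step 1
Reactants: 1 (E)-3-methyl-4-oxobut-2-en-1-yl acetate
Product: 2 (E)-4-hydroxy-2-methylbut-2-enal
Conditions: K2CO3 (0.1 equiv), MeOH, 0 °C
Reagents that add atoms: none
Why: Carbonate-catalysed methanolysis (transesterification) of the primary allylic acetate should free the C6 hydroxyl without touching the E-enal.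

Step 2
Reactants: 3 2,2-dimethyl-1,3-dioxane-4,6-dione; 4 3-chloropropanoyl chloride
Product: 5 5-(3-chloro-1-hydroxypropylidene)-2,2-dimethyl-1,3-dioxane-4,6-dione
Conditions: pyridine (2 equiv), CH2Cl2, 0 °C → rt
Reagents that add atoms: none
Why: C-acylation of the acidic cyclic malonate by the acid chloride gives the enolised acyl derivative, the usual activated precursor of β-keto esters.

Step 3
Reactants: 5 acyl dioxanedione; 2 (E)-4-hydroxy-2-methylbut-2-enal
Product: 6 (E)-3-methyl-4-oxobut-2-en-1-yl 5-chloro-3-oxopentanoate
Conditions: toluene, 80 °C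
Reagents that add atoms: none
Why: Thermolysis releases acetone and CO2 to give an acylketene that the primary alcohol traps, a standard β-keto ester synthesis that tolerates the enal and the β-chloro ketone.

Step 4
Reactants: 6 (E)-3-methyl-4-oxobut-2-en-1-yl 5-chloro-3-oxopentanoate
Product: 10 cis-fused ring A keto aldehyde γ-lactone bearing allyl at C10, via lactone Michael adduct 7 (not isolated), via C10-allyl chloro ketone 8 (not isolated), via vinyl ketone 9 (not isolated)
Conditions: 9-amino-9-deoxy-epi-quinine (20 mol %), CF3CO2H (40 mol %), toluene, 0 °C → rt; then MeCN, allyl bromide (1.1 equiv), Cs2CO3 (3 equiv), 0 → 40 °C (one pot)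
Reagents that add atoms: allyl bromide (C=CCBr)
Why: The amine salt converts the α-branched enal into an iminium ion and the β-keto ester enol adds through C10 to C5 (5-exo-trig Michael addition), closing the temporary γ-lactone with C5 set by the face the catalyst leaves open; after the switch to carbonate the β-keto lactone is C-allylated at C10 trans to the C5 side chain (the allyl CH2 becomes C9), HCl is lost by E1cB to unmask the vinyl ketone, and the enolate of the C19 aldehyde adds through C4 to C3 (6-endo-trig Michael addition), closing ring A by the C3–C4 bond. The closest known reaction types are the iminium-catalysed Michael addition of 1,3-dicarbonyl compounds to enals and the base-mediated double Michael annulation of 3-oxopent-4-enoates. Ring A can close only cis-fused on the five-membered lactone, which puts C20 and C6 on one face, and C4 is set in a chair-like transition state in which the enolate C=C lies synclinal to the enone with the small planar C19 terminus axial next to the axial C20 carbonyl and the methyl group equatorial. The step needs C- rather than O-allylation and a single allylation, secured by the soft bromide and by C10–H being by far the most acidic site, and it needs ring closure to outrun retro-Michael cleavage of the C5–C10 bond, which the intramolecular attack on an unhindered vinyl ketone should ensure.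

Step 5
Reactants: 10 ring A keto aldehyde γ-lactone
Product: 11 C1,C19-diol γ-lactone (C1–OH cis to C20)
Conditions: NaBH4, MeOH/THF, −20 → 0 °C
Reagents that add atoms: none
Why: Borohydride reduces the C19 aldehyde and the C1 ketone but not the lactone, and hydride should enter C1 axially on the face opposite the axial C20 carbonyl, so that the new hydroxyl is equatorial and cis to C20.

Step 6
Reactants: 11 C1,C19-diol γ-lactone
Product: 12 C19 TBDPS ether
Conditions: TBDPSCl (1.1 equiv), imidazole, DMF, 0 °C → rt
Reagents that add atoms: tert-butyl(chloro)diphenylsilane (CC(C)(C)[Si](Cl)(c1ccccc1)c1ccccc1)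
Why: The bulky silyl chloride should silylate the primary C19 hydroxyl in preference to the hindered secondary C1 hydroxyl (selective silyl ether formation).

Step 7
Reactants: 12 C19 TBDPS ether
Product: 13 C1,C6,C20-triol
Conditions: LiAlH4, THF, 0 °C → rt
Reagents that add atoms: none
Why: Hydride reduction of the γ-lactone removes the temporary ring and delivers C20 and C6 as primary alcohols, while the silyl ether and the alkene are inert.

Step 8
Reactants: 13 C1,C6,C20-triol
Product: 14 C6 monoacetate
Conditions: AcCl (1.05 equiv), 2,4,6-collidine, CH2Cl2, −78 °C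
Reagents that add atoms: acetyl chloride (CC(Cl)=O)
Why: Kinetic acylation at low temperature should pick the unhindered primary C6 hydroxyl over the neopentyl C20 hydroxyl and the secondary C1 hydroxyl.

Step 9
Reactants: 14 C6 monoacetate
Product: 15 (E)-propenyl compound
Conditions: RuHCl(CO)(PPh3)3 (5 mol %), toluene, 80 °C
Reagents that add atoms: none
Why: The ruthenium hydride moves the terminal double bond into the (E)-propenyl position by hydrometalation and β-hydride elimination (alkene isomerisation), which sets up the one-carbon degradation to C9.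

Step 10
Reactants: 15 (E)-propenyl compound
Product: 16 C9 aldehyde
Conditions: O3, CH2Cl2/MeOH, −78 °C; then Me2S
Reagents that add atoms: ozone ([O-][O+]=O)
Why: Ozonolysis with reductive work-up cleaves the only alkene to the C9 aldehyde and acetaldehyde.

Step 11
Reactants: 16 C9 aldehyde; 17 methyl 3-oxobutanoate
Product: 19 spiro 3-acetyl-5,6-dihydropyran-2-one with free C1–OH, via Knoevenagel adduct 18 (not isolated)
Conditions: piperidine (0.2 equiv), AcOH (0.2 equiv), 4 Å molecular sieves, toluene, 60 °C
Reagents that add atoms: none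
Why: Knoevenagel condensation followed by intramolecular transesterification (as in 3-acylcoumarin formation) should close the six-membered lactone through the primary C20 hydroxyl, which allylic 1,3-strain holds next to the Z-ester, in preference to the secondary C1 hydroxyl.

Step 12
Reactants: 19 spiro lactone alcohol
Product: 20 C1,C6-diacetate
Conditions: Ac2O, pyridine, DMAP (cat.), CH2Cl2, rt
Reagents that add atoms: acetic anhydride (CC(=O)OC(C)=O)
Why: DMAP-catalysed esterification of the remaining secondary hydroxyl.

Step 13
Reactants: 20 C1,C6-diacetate; 21 buta-1,3-diene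
Product: 22 cis-fused Diels–Alder adduct (ring C, C12=C13)
Conditions: ZnCl2 (1.5 equiv), buta-1,3-diene (excess), CH2Cl2, sealed tube, 0 °C → rt
Reagents that add atoms: none
Why: Lewis-acid-promoted Diels–Alder reaction of the doubly activated alkylidene β-keto lactone is suprafacial (cis fusion, fixing C8 relative to C9) and should occur on the lactone face flanked by C1, anti to the C10–C5 bond whose side carries CH2OAc and the axial CH2OTBDPS group.

Step 14
Reactants: 22 Diels–Alder adduct
Product: 23 C15 TBS enol ether
Conditions: TBSOTf, Et3N, CH2Cl2, 0 °C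
Reagents that add atoms: tert-butyldimethylsilyl trifluoromethanesulfonate (CC(C)(C)[Si](C)(C)OS(=O)(=O)C(F)(F)F)
Why: Soft enolisation can only occur towards the acetyl methyl group (C16) because C8 is quaternary, and acetates and the lactone are not enolised under these conditions.

Step 15
Reactants: 23 C15 TBS enol ether
Product: 24 bicyclo[3.2.1]octenone (C11=C12)
Conditions: Pd(OAc)2 (10 mol %), O2 (1 atm), DMSO, 45 °C
Reagents that add atoms: none
Why: Divalent palladium turns the enol silane into a palladium enolate that adds 5-exo across C13=C12 (C16–C13 bond), and β-hydride elimination towards C11 releases the product in a Saegusa-type oxidative cycloalkenylation; the two-carbon bridge can only form cis, which fixes C13.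

Step 16
Reactants: 24 bicyclo[3.2.1]octenone
Product: 25 saturated C15 ketone
Conditions: H2 (1 atm), Pd/C (10 wt % Pd), EtOAc, rt
Reagents that add atoms: none
Why: Heterogeneous hydrogenation saturates the disubstituted C11=C12 alkene and creates no stereocentre.

Step 17
Reactants: 25 saturated C15 ketone
Product: 26 19-O-TBDPS-isodojaponin D
Conditions: paraformaldehyde, N-methylanilinium trifluoroacetate, THF, reflux
Reagents that add atoms: formaldehyde (C=O)
Why: Mannich-type α-methylenation (aminomethylation, then elimination) can occur only at C16 because C8 is quaternary.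

Step 18
Reactants: 26 19-O-TBDPS-isodojaponin D
Product: 27 isodojaponin D
Conditions: HF·pyridine, THF/pyridine, 0 °C → rt
Reagents that add atoms: none
Why: Fluoride cleaves the silyl ether under mildly acidic conditions that should leave the acetates, the lactone and the enone intact.

**Compound list**

1 | (E)-3-methyl-4-oxobut-2-en-1-yl acetate | CC(=O)OC/C=C(\C)C=O | starting material
2 | (E)-4-hydroxy-2-methylbut-2-enal | OC/C=C(\C)C=O | intermediate
3 | 2,2-dimethyl-1,3-dioxane-4,6-dione | CC1(C)OC(=O)CC(=O)O1 | starting material
4 | 3-chloropropanoyl chloride | ClCCC(Cl)=O | starting material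
5 | 5-(3-chloro-1-hydroxypropylidene)-2,2-dimethyl-1,3-dioxane-4,6-dione | CC1(C)OC(=O)C(=C(O)CCCl)C(=O)O1 | intermediate
6 | (E)-3-methyl-4-oxobut-2-en-1-yl 5-chloro-3-oxopentanoate | ClCCC(=O)CC(=O)OC/C=C(\C)C=O | intermediate
7 | 3-(3-chloropropanoyl)-4-(1-oxopropan-2-yl)dihydrofuran-2(3H)-one; C5 configured, C10 and C4 as epimer mixtures | O=C1OC[C@H](C(C)C=O)C1C(=O)CCCl | intermediate
8 | 3-allyl-3-(3-chloropropanoyl)-4-(1-oxopropan-2-yl)dihydrofuran-2(3H)-one; allyl trans to the side chain | O=C1OC[C@H](C(C)C=O)[C@]1(CC=C)C(=O)CCCl | intermediate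
9 | 3-acryloyl-3-allyl-4-(1-oxopropan-2-yl)dihydrofuran-2(3H)-one; allyl trans to the side chain | O=C1OC[C@H](C(C)C=O)[C@]1(CC=C)C(=O)C=C | intermediate
10 | cis-fused 7a-allyl-4-methyl-1,7-dioxooctahydroisobenzofuran-4-carbaldehyde; formyl (C19) cis to the lactone bridge (C20, C6), allyl trans | C=CC[C@]1(C(=O)OC2)C(=O)CC[C@@](C)(C=O)[C@H]12 | intermediate
11 | cis-fused 7a-allyl-7-hydroxy-4-(hydroxymethyl)-4-methylhexahydroisobenzofuran-1(3H)-one; 7-OH (C1) and CH2OH (C19) cis to the lactone bridge | C=CC[C@]1(C(=O)OC2)[C@@H](O)CC[C@@](C)(CO)[C@H]12 | intermediate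
12 | C19 tert-butyldiphenylsilyl ether of 11 | C=CC[C@]1(C(=O)OC2)[C@@H](O)CC[C@@](C)(CO[Si](c3ccccc3)(c3ccccc3)C(C)(C)C)[C@H]12 | intermediate
13 | ring A triol: cyclohexane with C10 (allyl, CH2OH), C1–OH, C4 (CH3, CH2OTBDPS) and C5–CH2OH; C20, O1, C19 and C6 all cis, allyl trans | C=CC[C@]1(CO)[C@@H](O)CC[C@@](C)(CO[Si](c2ccccc2)(c2ccccc2)C(C)(C)C)[C@H]1CO | intermediate
14 | C6 monoacetate of 13 | C=CC[C@]1(CO)[C@@H](O)CC[C@@](C)(CO[Si](c2ccccc2)(c2ccccc2)C(C)(C)C)[C@H]1COC(C)=O | intermediate
15 | (E)-prop-1-enyl isomer of 14 | C/C=C/[C@]1(CO)[C@@H](O)CC[C@@](C)(CO[Si](c2ccccc2)(c2ccccc2)C(C)(C)C)[C@H]1COC(C)=O | intermediate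
16 | C9 aldehyde: C10 bears CHO and CH2OH | O=C[C@]1(CO)[C@@H](O)CC[C@@](C)(CO[Si](c2ccccc2)(c2ccccc2)C(C)(C)C)[C@H]1COC(C)=O | intermediate
17 | methyl 3-oxobutanoate | CC(=O)CC(=O)OC | starting material
18 | Knoevenagel adduct: methyl 2-acetylacrylate attached through its β-carbon (C9) to C10, ester cis to C10 | COC(=O)/C(C(C)=O)=C\[C@]1(CO)[C@@H](O)CC[C@@](C)(CO[Si](c2ccccc2)(c2ccccc2)C(C)(C)C)[C@H]1COC(C)=O | intermediate
19 | spiro lactone: 3-acetyl-5,6-dihydro-2H-pyran-2-one spiro-joined at C10 to ring A (C1–OH, C6–OAc, C19–OTBDPS) | CC(=O)C1=C[C@]2(COC1=O)[C@@H](O)CC[C@@](C)(CO[Si](c3ccccc3)(c3ccccc3)C(C)(C)C)[C@H]2COC(C)=O | intermediate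
20 | C1 acetate of 19 | CC(=O)C1=C[C@]2(COC1=O)[C@@H](OC(C)=O)CC[C@@](C)(CO[Si](c3ccccc3)(c3ccccc3)C(C)(C)C)[C@H]2COC(C)=O | intermediate
21 | buta-1,3-diene | C=CC=C | starting material
22 | Diels–Alder adduct: cyclohexene ring C (C12=C13) cis-fused to the δ-lactone, C8 bearing acetyl | CC(=O)[C@]12CC=CC[C@H]1[C@]3(COC2=O)[C@@H](OC(C)=O)CC[C@@](C)(CO[Si](c4ccccc4)(c4ccccc4)C(C)(C)C)[C@H]3COC(C)=O | intermediate
23 | tert-butyldimethylsilyl enol ether of 22 (C15(OTBS)=C16H2) | C=C(O[Si](C)(C)C(C)(C)C)[C@]12CC=CC[C@H]1[C@]3(COC2=O)[C@@H](OC(C)=O)CC[C@@](C)(CO[Si](c4ccccc4)(c4ccccc4)C(C)(C)C)[C@H]3COC(C)=O | intermediate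
24 | bicyclo[3.2.1]oct-ene-15-one: rings C and D closed, C11=C12, C16 as CH2 | C1C(=O)[C@]23C[C@H]1C=C[C@H]2[C@]1(COC3=O)[C@@H](OC(C)=O)CC[C@@](C)(CO[Si](c4ccccc4)(c4ccccc4)C(C)(C)C)[C@H]1COC(C)=O | intermediate
25 | 11,12-dihydro derivative of 24 | C1C(=O)[C@]23C[C@H]1CC[C@H]2[C@]1(COC3=O)[C@@H](OC(C)=O)CC[C@@](C)(CO[Si](c4ccccc4)(c4ccccc4)C(C)(C)C)[C@H]1COC(C)=O | intermediate
26 | 19-O-tert-butyldiphenylsilyl-isodojaponin D | C=C1C(=O)[C@]23C[C@H]1CC[C@H]2[C@]1(COC3=O)[C@@H](OC(C)=O)CC[C@@](C)(CO[Si](c4ccccc4)(c4ccccc4)C(C)(C)C)[C@H]1COC(C)=O | intermediate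
27 | isodojaponin D | C=C1C(=O)[C@]23C[C@H]1CC[C@H]2[C@]1(COC3=O)[C@@H](OC(C)=O)CC[C@@](C)(CO)[C@H]1COC(C)=O | target

**Step count**

Total steps: 18. Longest linear sequence: 17 (steps 1 and 3–18 from compound 1; step 2 prepares compound 5).

**Steps most likely to fail**

Step 4. The ring-closing Michael addition may show poor facial discrimination, with the methyl group rather than the enolate terminus taking the axial site at C4. The C5 configuration may also erode by retro-Michael cleavage once C10 is quaternary. The fallback leaves the C4 methyl group out of the cascade and introduces it afterwards by enolate alkylation. It sets out from compound 5, which is heated with (E)-4-hydroxybut-2-enal F1 (freed from (E)-4-acetoxybut-2-enal by the methanolysis of step 1) to give (E)-4-oxobut-2-en-1-yl 5-chloro-3-oxopentanoate F2. Under the two-stage conditions of step 4, with a diarylprolinol trimethylsilyl ether as the amine for this unbranched enal, F2 should pass through the C4-unsubstituted lactone F3, the C10-allyl chloro ketone F4 and the vinyl ketone F5 to the C4-unsubstituted bicyclic keto aldehyde F6, in which C4 is tertiary and epimerisable. The potassium enolate of the aldehyde of F6 (KOt-Bu, THF/t-BuOH, −20 °C) is then C-methylated with iodomethane on the face opposite the axial C20 carbonyl, the classical outcome for an exocyclic C4 enolate 1,3 to an axial C10 substituent. This comes back to the route at compound 10.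

Step 13. The two faces of the spiro lactone may not be distinguished well enough, which would give the adduct epimeric at C8 and C9. The fallback delivers the diene from the C1 oxygen through a temporary silicon tether. It sets out from compound 19, which is silylated with (buta-1,3-dien-2-yl)chlorodimethylsilane and imidazole to the dienyl silyl ether F7. Heating in toluene should bring about a type 2 intramolecular Diels–Alder reaction to the silicon-bridged adduct F8, since the tethered diene can reach only the C1 face. Protodesilylation of the vinylsilane with CF3CO2H (ipso protonation, alkene position kept) and aqueous work-up should give the C1-hydroxy cycloadduct F9. Acetylation as in step 12 comes back to the route at compound 22.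

Step 15. The catalyst may die as palladium black, the enol silane may be protodesilylated back to the methyl ketone, or 6-endo closure to a bicyclo[2.2.2]octane may compete. The fallback closes ring D by a radical reaction. It sets out from compound 23, which is brominated with N-bromosuccinimide to the bromomethyl ketone F10. Tributyltin hydride and AIBN in benzene at 80 °C then generate the α-keto radical at C16; 5-exo-trig addition to C13 and hydrogen-atom transfer to C12 should give the saturated ketone directly. This comes back to the route at compound 25 and bypasses step 16.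

**Further compounds**

F1 | step 4 | (E)-4-hydroxybut-2-enal | OC/C=C/C=O
F2 | step 4 | (E)-4-oxobut-2-en-1-yl 5-chloro-3-oxopentanoate | ClCCC(=O)CC(=O)OC/C=C/C=O
F3 | step 4 | 3-(3-chloropropanoyl)-4-(2-oxoethyl)dihydrofuran-2(3H)-one | O=C1OC[C@H](CC=O)C1C(=O)CCCl
F4 | step 4 | 3-allyl-3-(3-chloropropanoyl)-4-(2-oxoethyl)dihydrofuran-2(3H)-one, allyl trans to the side chain | O=C1OC[C@H](CC=O)[C@]1(CC=C)C(=O)CCCl
F5 | step 4 | 3-acryloyl-3-allyl-4-(2-oxoethyl)dihydrofuran-2(3H)-one | O=C1OC[C@H](CC=O)[C@]1(CC=C)C(=O)C=C
F6 | step 4 | cis-fused 7a-allyl-1,7-dioxooctahydroisobenzofuran-4-carbaldehyde (C4 epimerisable) | C=CC[C@]1(C(=O)OC2)C(=O)CCC(C=O)[C@H]12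
F7 | step 13 | C1 (buta-1,3-dien-2-yl)dimethylsilyl ether of 19 | CC(=O)C1=C[C@]2(COC1=O)[C@@H](O[Si](C)(C)C(=C)C=C)CC[C@@](C)(CO[Si](c3ccccc3)(c3ccccc3)C(C)(C)C)[C@H]2COC(C)=O
F8 | step 13 | silicon-bridged cycloadduct (Si on C12, O–Si bridge to C1) | CC(=O)[C@]12CC=C3C[C@H]1[C@]4(COC2=O)[C@@H](O[Si]3(C)C)CC[C@@](C)(CO[Si](c5ccccc5)(c5ccccc5)C(C)(C)C)[C@H]4COC(C)=O
F9 | step 13 | C1-hydroxy Diels–Alder adduct (22 lacking the C1 acetyl group) | CC(=O)[C@]12CC=CC[C@H]1[C@]3(COC2=O)[C@@H](O)CC[C@@](C)(CO[Si](c4ccccc4)(c4ccccc4)C(C)(C)C)[C@H]3COC(C)=O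
F10 | step 15 | bromomethyl ketone of 22 (C16–Br) | BrCC(=O)[C@]12CC=CC[C@H]1[C@]3(COC2=O)[C@@H](OC(C)=O)CC[C@@](C)(CO[Si](c4ccccc4)(c4ccccc4)C(C)(C)C)[C@H]3COC(C)=O
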